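A small charge of partner, 0.0800 M against 0.25 M of starting material, can make little single product, while a large charge can carry it on to double product, so you want to know where the yield stands between these two.

| setting | north-west | south-west | south |
|---|---|---|---|
| starting material | 0.25 M | 0.25 M | 0.25 M |
| partner | 0.0800 M | 0.200 M | 0.600 M |
| time | 15 h | 15 h | 15 h |

    starting material + partner → single product (k1 = 5.0 × 10⁻⁴ M⁻¹ s⁻¹)
    starting material + partner → other mono adduct (k2 = 8.5 × 10⁻⁵ M⁻¹ s⁻¹)
    partner + single product → double product (k3 = 5.3 × 10⁻⁴ M⁻¹ s⁻¹)
    partner + other mono adduct → double product (k4 = 1.0 × 10⁻⁴ M⁻¹ s⁻¹)
    starting material ⇌ dormant form (K5 = 0.53, k5 = 2.8 × 10⁻⁵ s⁻¹)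

- amount of single product at the end, in percent of the starting material charged for north-west, south-west, south, in this order
- the shape of the row from first to last (falls all the way / rises, then falls / rises all the way / hardly changes / falls, then rises)

- "hardly changes" means that all values lie within two and a half points (for a concentration: within two and a half percent of the largest)
- run time (north-west): 15 h

Start with the race for single product. It gains at 5.0 × 10⁻⁴ M⁻¹ s⁻¹ times c(starting material) times c(partner) and loses at 5.3 × 10⁻⁴ M⁻¹ s⁻¹ times c(single product) times c(partner). Partner stands as a factor in both, so it cancels. Single product stops gaining when c(single product)/c(starting material) reaches 0.943, the balance ratio, at any partner concentration.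

Now take two extremes. In the first, the second addition is switched off, so each partner makes one mono adduct and single product receives the share 85.5 %. That gives 27.4 % in north-west and 68.4 % in south-west.

In the second, partner stays in pseudo-first-order excess. Single product then climbs to the balance ratio and peaks near 33.0 % of the charge, after which it falls.

I take the lower of the two figures as a ceiling for each flask, so I expect under 27.4 % in north-west and under 33.0 % in south-west. South keeps 0.100 M of partner even with two partners taken per starting material charged. At that concentration step three has a half-life of 3.63 h, shorter than the 15 h of the run, so I expect a few percent there.

The dormant form relaxes with a half-life of 2.38 h, shorter than the run, and at equilibrium holds 34.6 % of starting material and dormant form together. This lowers c(starting material) further, which is one more reason to stay under those figures.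

The forecast gives 19 %, 26 % and 2 %, with the shape rises, then falls, saying that “the excess partner drives almost everything on to the double product”. My ceilings for north-west and south-west, 27.4 % and 33.0 %, stand higher than its values for those flasks.

The flask gives 19.6 %, 28.6 % and 2.00 %, and the shape is rises, then falls. In south-west, partner is down to 0.770 % of its charge at 15.0 h, with 27.4 % of the starting material left. The ratio of single product to starting material there reads 1.04, above the balance ratio of 0.943. In south, the same ratio at 15.0 h reads 1.89, also above it, and single product has gone from 6.63 % at 7.50 h to 2.00 %.

The constants belong to no real substance; the result is computed.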